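**Plan**
1. Cuts, in retrosynthetic order: the three methoxymethyl acetals; C2–C1' (ring B delivered as an arylboronic acid to a chromone); ring C at O1–C2, C3–C4 and C4–C4a (ynone from an ortho-formylated phenol); ring A at C4a–C5, C7–C8, C4a–C8a and C6–C7, leaving an alkenyl diazoketone and 1-siloxypropyne.
2. Enabling feature: ring A is a fully substituted phloroglucinol in which oxygen on C5, C7 and C8a alternates with carbon on C6 (prenyl), C8 (methyl) and C4a. A vinylketene/siloxyalkyne benzannulation builds exactly this alternation and releases O5, O7 and O1 as acetal, free phenol and silyl ether, so the oxygen that becomes the ring C heteroatom is marked from the start.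
3. Forward order: ring A (step 6), then ring C by formylation at C4a, alkynylation and oxidative 6-endo closure (steps 9–11), then ring B at C2 (step 14), then deprotection.
4. Stereochemistry: the single stereocenter C2 (S) is set under catalyst control in the rhodium/chiral bisphosphine 1,4-addition of step 14 and afterwards meets only dilute acid.

Key step: step 6

Flavanone numbering (O1, C2–C4, C4a, C5–C8, C8a; ring B primed) is used for the ring atoms throughout, also in precursors.
Assumption: the (S)-configured biaryl bisphosphine is taken to deliver aryl to the C2 face that gives 2S, by analogy with 2-cyclohexenone (the (R)-ligand is used if the sense is opposite); enol ethers are drawn as the expected Z isomers, a geometry that is erased when ring A aromatises.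

**Step 1**
Reactants: 1 5-bromo-2-methylpent-2-ene; 2 dimethyl oxalate
Product: 4 methyl 6-methyl-2-oxohept-5-enoate, via homoprenylmagnesium bromide 3 (not isolated)
Conditions: Mg, THF, 25 °C; then 2 (2 equiv), THF, −78 °C; aq. NH4Cl
Reagents that add atoms: none
Why: Monoaddition of a Grignard reagent to a dialkyl oxalate (nucleophilic acyl substitution) should stop at the α-keto ester, because the magnesium hemiketalate survives at −78 °C and the oxalate is in excess.

**Step 2**
Reactants: 4 methyl 6-methyl-2-oxohept-5-enoate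
Product: 5 methyl (2Z)-2-(methoxymethoxy)-6-methylhepta-2,5-dienoate
Conditions: KHMDS, THF/DMPU, −78 °C (ester added to base); MOMCl, −78 → 0 °C
Reagents that add atoms: chloromethyl methyl ether, COCCl
Why: Only C3 can be enolised, and the hard chloromethyl ether should alkylate the potassium enolate on oxygen (enolate O-alkylation), mainly as the Z isomer that avoids allylic strain with the ester.

**Step 3**
Reactants: 5 methyl (2Z)-2-(methoxymethoxy)-6-methylhepta-2,5-dienoate
Product: 6 (2Z)-2-(methoxymethoxy)-6-methylhepta-2,5-dienoic acid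
Conditions: LiOH, THF/H2O, 0 → 25 °C; then 0.5 M HCl to pH 4, 0 °C
Reagents that add atoms: lithium hydroxide, [Li+].[OH-]
Why: Saponification of the methyl ester with hydroxide; the enol acetal is base-stable and the acid is set free only briefly at pH 4 in the cold.

**Step 4**
Reactants: 6 (2Z)-2-(methoxymethoxy)-6-methylhepta-2,5-dienoic acid
Product: 8 (3Z)-1-diazo-3-(methoxymethoxy)-7-methylocta-3,6-dien-2-one, via mixed isobutyl carbonic anhydride 7 (not isolated)
Conditions: i-BuOCOCl, Et3N, THF, −15 °C; then CH2N2 (excess), Et2O, 0 → 25 °C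
Reagents that add atoms: diazomethane, C=[N+]=[N-]
Why: Acylation of diazomethane by a mixed carbonic anhydride (first stage of the Arndt–Eistert sequence) runs under amine-buffered conditions that spare the enol acetal, and the trisubstituted, oxygen-bearing double bond is a poor dipolarophile.

**Step 5**
Reactants: 9 ethyl acetate
Product: 11 triisopropyl(prop-1-ynyloxy)silane, via lithium propynolate 10 (not isolated)
Conditions: LiTMP, CH2Br2, THF, −78 °C; then 9; LiHMDS; n-BuLi, −78 → 25 °C; TIPSCl, −78 → 0 °C
Reagents that add atoms: dibromomethane, BrCBr; chlorotriisopropylsilane, CC(C)[Si](Cl)(C(C)C)C(C)C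
Why: Kowalski ester homologation: dibromomethyllithium adds to the ester, bromine–lithium exchange on the dibromo enolate triggers migration of methyl with loss of bromide to the ynolate, and the bulky silyl chloride caps it on oxygen.

**Step 6**
Reactants: 8 (3Z)-1-diazo-3-(methoxymethoxy)-7-methylocta-3,6-dien-2-one; 11 triisopropyl(prop-1-ynyloxy)silane
Product: 16 3-(methoxymethoxy)-6-methyl-2-(3-methylbut-2-enyl)-5-(triisopropylsilyloxy)phenol, via vinylketene 12 (not isolated), via alkenylcyclobutenone 13 (not isolated), via dienylketene 14 (not isolated), via cyclohexadienone 15 (not isolated)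
Conditions: hν (254 nm, quartz), 11 (1.5 equiv), degassed ClCH2CH2Cl, 25 °C; then 80 °C in the dark
Reagents that add atoms: none
Why: Light expels N2 from 8 and the alkenyl carbon C5 migrates to the former diazo carbon C4a (photochemical Wolff rearrangement, new C4a–C5 bond) to give vinylketene 12, whose ketene C=C adds across the triple bond of 11 in a [2+2] cycloaddition (C7–C8 and C4a–C8a) to give cyclobutenone 13. On warming, 13 reopens by 4π electrocyclic cleavage of the C4a–C7 bond to dienylketene 14, and ring A is closed by thermal 6π disrotatory electrocyclisation between C6 and C7 to dienone 15, which tautomerises to phenol 16. The closest known reaction is the Danheiser benzannulation in its photochemical Wolff variant with siloxyalkynes, which gives resorcinol monosilyl ethers; here the diazoketone additionally carries an enol acetal oxygen on C5. No stereocenter is formed. The selectivity needed is the orientation of the [2+2] step, fixed by polarisation: the methyl-bearing carbon of the ynol ether is the nucleophilic terminus and bonds to the electrophilic ketene carbon C7, so methyl (C8) lies next to the new hydroxyl and the silyloxy carbon (C8a) next to C4a. The Z enol ether holds the allylic CH2 away from the ketene, which excludes a 1,5-hydrogen shift and leaves only hydrogen inside the closing triene, and prenyl and methyl cannot exchange positions because they ride on different partners.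

**Step 7**
Reactants: 16 3-(methoxymethoxy)-6-methyl-2-(3-methylbut-2-enyl)-5-(triisopropylsilyloxy)phenol
Product: 17 [3,5-bis(methoxymethoxy)-2-methyl-4-(3-methylbut-2-enyl)phenoxy]triisopropylsilane
Conditions: NaH, DMF, 0 °C; MOMCl, 0 → 25 °C
Reagents that add atoms: chloromethyl methyl ether, COCCl
Why: O-Alkylation of the sodium phenoxide with chloromethyl methyl ether (acetal protection); the aryl silyl ether tolerates NaH, and the silyl group cannot migrate between oxygens that are meta to each other.

**Step 8**
Reactants: 17 [3,5-bis(methoxymethoxy)-2-methyl-4-(3-methylbut-2-enyl)phenoxy]triisopropylsilane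
Product: 18 3,5-bis(methoxymethoxy)-2-methyl-4-(3-methylbut-2-enyl)phenol
Conditions: TBAF, THF, 0 °C; aq. NH4Cl
Reagents that add atoms: none
Why: Fluoride cleaves the aryl silicon–oxygen bond (desilylation) and frees O1 alone, since acetals are inert to fluoride.

**Step 9**
Reactants: 18 3,5-bis(methoxymethoxy)-2-methyl-4-(3-methylbut-2-enyl)phenol
Product: 19 2-hydroxy-4,6-bis(methoxymethoxy)-3-methyl-5-(3-methylbut-2-enyl)benzaldehyde
Conditions: MgCl2, Et3N, (CH2O)n, MeCN, reflux
Reagents that add atoms: paraformaldehyde (reacts as formaldehyde), C=O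
Why: Magnesium-mediated ortho-formylation of a phenol (Casnati–Skattebøl reaction): the chelated magnesium phenoxide adds formaldehyde at the ortho carbon and a second formaldehyde takes up hydride, and C4a is the only unsubstituted ring position.

**Step 10**
Reactants: 19 2-hydroxy-4,6-bis(methoxymethoxy)-3-methyl-5-(3-methylbut-2-enyl)benzaldehyde
Product: 20 2-(1-hydroxyprop-2-ynyl)-3,5-bis(methoxymethoxy)-6-methyl-4-(3-methylbut-2-enyl)phenol (racemic, used crude)
Conditions: HC≡CMgBr (3 equiv), THF, 0 → 25 °C; aq. NH4Cl
Reagents that add atoms: ethynylmagnesium bromide, C#C[Mg]Br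
Why: Addition of an alkynyl Grignard reagent to the aldehyde after the first equivalent has deprotonated the phenol; the carbinol center is formed without control and is erased in step 11.

**Step 11**
Reactants: 20 2-(1-hydroxyprop-2-ynyl)-3,5-bis(methoxymethoxy)-6-methyl-4-(3-methylbut-2-enyl)phenol
Product: 22 5,7-bis(methoxymethoxy)-8-methyl-6-(3-methylbut-2-enyl)-4H-chromen-4-one, via ynone 21 (not isolated)
Conditions: MnO2, CH2Cl2, 25 °C; filter; K2CO3, acetone, 25 °C
Reagents that add atoms: none
Why: MnO2 oxidises the benzylic propargylic alcohol to the ynone, and the ortho phenoxide then closes ring C by 6-endo-dig conjugate addition (oxa-Michael), the mode favoured for aryl ynones in an aprotic medium; O1 is the only free oxygen, so the chromone has O1 beside C8.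

**Step 12**
Reactants: 23 4-bromophenol
Product: 24 1-bromo-4-(methoxymethoxy)benzene
Conditions: MOMCl, i-Pr2NEt, CH2Cl2, 0 → 25 °C
Reagents that add atoms: chloromethyl methyl ether, COCCl
Why: O-Alkylation of the phenol with chloromethyl methyl ether and a hindered amine base (acetal protection).

**Step 13**
Reactants: 24 1-bromo-4-(methoxymethoxy)benzene
Product: 26 [4-(methoxymethoxy)phenyl]boronic acid, via aryllithium 25 (not isolated)
Conditions: n-BuLi, THF, −78 °C; B(Oi-Pr)3, −78 → 0 °C; aq. NH4Cl
Reagents that add atoms: triisopropyl borate, CC(C)OB(OC(C)C)OC(C)C; water, O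
Why: Bromine–lithium exchange followed by borylation of the aryllithium with a trialkyl borate and hydrolysis at near-neutral pH, which the acetal survives.

**Step 14**
Reactants: 22 5,7-bis(methoxymethoxy)-8-methyl-6-(3-methylbut-2-enyl)-4H-chromen-4-one; 26 [4-(methoxymethoxy)phenyl]boronic acid
Product: 27 (2S)-5,7-bis(methoxymethoxy)-2-[4-(methoxymethoxy)phenyl]-8-methyl-6-(3-methylbut-2-enyl)-2,3-dihydro-4H-chromen-4-one
Conditions: [Rh(OH)(cod)]2 (3 mol %), (S)-MeO-F12-BIPHEP [(S)-2,2'-bis[bis(3,4,5-trifluorophenyl)phosphino]-6,6'-dimethoxy-1,1'-biphenyl] (6.6 mol %), 26 (3 equiv), toluene/H2O, 40 °C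
Reagents that add atoms: none
Why: Rhodium-catalysed asymmetric 1,4-addition of an arylboronic acid to an enone (Hayashi–Miyaura reaction): the aryl rhodium complex of the chiral bisphosphine inserts the C2=C3 bond from one enantioface and the rhodium enolate is protonated by water, so that C2 is set as S by the ligand (catalyst control), while the electron-poor phosphine speeds insertion and disfavours a second, 1,2-addition.

**Step 15**
Reactants: 27 (2S)-5,7-bis(methoxymethoxy)-2-[4-(methoxymethoxy)phenyl]-8-methyl-6-(3-methylbut-2-enyl)-2,3-dihydro-4H-chromen-4-one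
Product: 28 (2S)-5,7-dihydroxy-2-(4-hydroxyphenyl)-8-methyl-6-(3-methylbut-2-enyl)-2,3-dihydro-4H-chromen-4-one
Conditions: HCl (3 M aq.), MeOH, 25 → 40 °C
Reagents that add atoms: none
Why: Acid-catalysed transacetalisation with methanol removes the three methoxymethyl groups; C2 is not epimerised because ring opening to the chalcone needs base, and dilute acid at this temperature should leave the prenyl group intact.

**Compound list**
1 | 5-bromo-2-methylpent-2-ene | CC(C)=CCCBr | starting material
2 | dimethyl oxalate | COC(=O)C(=O)OC | starting material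
3 | (4-methylpent-3-enyl)magnesium bromide (homoprenylmagnesium bromide) | CC(C)=CCC[Mg]Br | intermediate
4 | methyl 6-methyl-2-oxohept-5-enoate | COC(=O)C(=O)CCC=C(C)C | intermediate
5 | methyl (2Z)-2-(methoxymethoxy)-6-methylhepta-2,5-dienoate | COC(=O)/C(OCOC)=C/CC=C(C)C | intermediate
6 | (2Z)-2-(methoxymethoxy)-6-methylhepta-2,5-dienoic acid | OC(=O)/C(OCOC)=C/CC=C(C)C | intermediate
7 | (2Z)-2-(methoxymethoxy)-6-methylhepta-2,5-dienoic isobutyl carbonic anhydride | CC(C)COC(=O)OC(=O)/C(OCOC)=C/CC=C(C)C | intermediate
8 | (3Z)-1-diazo-3-(methoxymethoxy)-7-methylocta-3,6-dien-2-one | CC(C)=CC/C=C(OCOC)/C(=O)C=[N+]=[N-] | intermediate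
9 | ethyl acetate | CCOC(C)=O | starting material
10 | lithium prop-1-yn-1-olate | CC#C[O-].[Li+] | intermediate
11 | triisopropyl(prop-1-ynyloxy)silane (1-(triisopropylsilyloxy)propyne) | CC#CO[Si](C(C)C)(C(C)C)C(C)C | intermediate
12 | (3Z)-3-(methoxymethoxy)-7-methylocta-1,3,6-trien-1-one (vinylketene) | O=C=C/C(OCOC)=C/CC=C(C)C | intermediate
13 | 4-[(1Z)-1-(methoxymethoxy)-5-methylhexa-1,4-dienyl]-2-methyl-3-(triisopropylsilyloxy)cyclobut-2-en-1-one (racemic) | O=C1C(C)=C(O[Si](C(C)C)(C(C)C)C(C)C)C1/C(OCOC)=C/CC=C(C)C | intermediate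
14 | (3E,5Z)-5-(methoxymethoxy)-2,9-dimethyl-3-(triisopropylsilyloxy)deca-1,3,5,8-tetraen-1-one (dienylketene) | O=C=C(C)/C(O[Si](C(C)C)(C(C)C)C(C)C)=C\C(OCOC)=C\CC=C(C)C | intermediate
15 | 5-(methoxymethoxy)-2-methyl-6-(3-methylbut-2-enyl)-3-(triisopropylsilyloxy)cyclohexa-2,4-dien-1-one (racemic) | O=C1C(C)=C(O[Si](C(C)C)(C(C)C)C(C)C)C=C(OCOC)C1CC=C(C)C | intermediate
16 | 3-(methoxymethoxy)-6-methyl-2-(3-methylbut-2-enyl)-5-(triisopropylsilyloxy)phenol | CC(C)=CCc1c(O)c(C)c(O[Si](C(C)C)(C(C)C)C(C)C)cc1OCOC | intermediate
17 | [3,5-bis(methoxymethoxy)-2-methyl-4-(3-methylbut-2-enyl)phenoxy]triisopropylsilane | CC(C)=CCc1c(OCOC)c(C)c(O[Si](C(C)C)(C(C)C)C(C)C)cc1OCOC | intermediate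
18 | 3,5-bis(methoxymethoxy)-2-methyl-4-(3-methylbut-2-enyl)phenol | CC(C)=CCc1c(OCOC)c(C)c(O)cc1OCOC | intermediate
19 | 2-hydroxy-4,6-bis(methoxymethoxy)-3-methyl-5-(3-methylbut-2-enyl)benzaldehyde | CC(C)=CCc1c(OCOC)c(C)c(O)c(C=O)c1OCOC | intermediate
20 | 2-(1-hydroxyprop-2-ynyl)-3,5-bis(methoxymethoxy)-6-methyl-4-(3-methylbut-2-enyl)phenol (racemic) | CC(C)=CCc1c(OCOC)c(C)c(O)c(C(O)C#C)c1OCOC | intermediate
21 | 1-[2-hydroxy-4,6-bis(methoxymethoxy)-3-methyl-5-(3-methylbut-2-enyl)phenyl]prop-2-yn-1-one | CC(C)=CCc1c(OCOC)c(C)c(O)c(C(=O)C#C)c1OCOC | intermediate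
22 | 5,7-bis(methoxymethoxy)-8-methyl-6-(3-methylbut-2-enyl)-4H-chromen-4-one | CC(C)=CCc1c(OCOC)c(C)c2OC=CC(=O)c2c1OCOC | intermediate
23 | 4-bromophenol | Oc1ccc(Br)cc1 | starting material
24 | 1-bromo-4-(methoxymethoxy)benzene | COCOc1ccc(Br)cc1 | intermediate
25 | [4-(methoxymethoxy)phenyl]lithium | [Li]c1ccc(OCOC)cc1 | intermediate
26 | [4-(methoxymethoxy)phenyl]boronic acid | COCOc1ccc(B(O)O)cc1 | intermediate
27 | (2S)-5,7-bis(methoxymethoxy)-2-[4-(methoxymethoxy)phenyl]-8-methyl-6-(3-methylbut-2-enyl)-2,3-dihydro-4H-chromen-4-one | CC(C)=CCc1c(OCOC)c(C)c2c(c1OCOC)C(=O)C[C@@H](c1ccc(OCOC)cc1)O2 | intermediate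
28 | (2S)-5,7-dihydroxy-2-(4-hydroxyphenyl)-8-methyl-6-(3-methylbut-2-enyl)-2,3-dihydro-4H-chromen-4-one (5,7,4'-trihydroxy-8-methyl-6-prenylflavanone) | CC(C)=CCc1c(O)c(C)c2c(c1O)C(=O)C[C@@H](c1ccc(O)cc1)O2 | target

**Step count and risks**
Total: 15 steps. Longest linear sequence: 12 steps (steps 1–4, 6–11, 14, 15, from 5-bromo-2-methylpent-2-ene).

Steps most likely to fail:

1. Step 6 (benzannulation). The oxygen-substituted vinylketene may be used up by dimerisation or by acylating the phenol product faster than it adds to the siloxyalkyne, and short-wavelength light may degrade the enol acetal or the product. The fallback sets out from diazoketone 8 and returns at phenol 16. It separates ketene formation from the light. A silver-catalysed Wolff rearrangement of 8 in wet THF (PhCO2Ag, Et3N, dark) should give the homologous (Z)-3-(methoxymethoxy)-7-methylocta-3,6-dienoic acid F1, which is used at once. 1-Chloro-N,N,2-trimethylprop-1-en-1-amine should convert it under neutral conditions into (Z)-3-(methoxymethoxy)-7-methylocta-3,6-dienoyl chloride F2. Slow addition of F2 to 11 and Et3N in toluene at 25 °C generates vinylketene 12 by dehydrochlorination, and heating to 90 °C then carries 13, 14 and 15 through to 16 (thermal ketene/siloxyalkyne route to resorcinols).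

2. Step 14 (asymmetric aryl addition). Insertion of the electron-rich, peri-alkoxylated C2=C3 bond may be slow, so that protodeboronation of the electron-rich boronic acid or ring opening of the rhodium enolate to a chalcone takes over; facial selectivity may also be insufficient. The fallback sets out from chromone 22 and returns at 27. Aryllithium 25 (from 24 as in step 13) and CuI should give lithium bis[4-(methoxymethoxy)phenyl]cuprate F3, which adds to 22 in THF at −78 °C in the presence of TMSCl. The 4-(trimethylsilyloxy)-2H-chromene silyl enol ether F4 is hydrolysed on work-up to the racemic form of 27, rac-5,7-bis(methoxymethoxy)-2-[4-(methoxymethoxy)phenyl]-8-methyl-6-(3-methylbut-2-enyl)chroman-4-one F5. Kinetic resolution by asymmetric transfer hydrogenation (RuCl(p-cymene)[(R,R)-TsDPEN], HCO2H/Et3N, EtOAc, 25 °C) is expected to reduce the 2R enantiomer to the cis alcohol (2R,4R)-5,7-bis(methoxymethoxy)-2-[4-(methoxymethoxy)phenyl]-8-methyl-6-(3-methylbut-2-enyl)chroman-4-ol F6 and to leave the 2S ketone 27, which is separated by chromatography.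

3. Step 4 (diazoketone). Diazomethane may add as a 1,3-dipole to the conjugated double bond of the activated acid, and the enol acetal may be lost during activation. The fallback sets out from acid 6 and returns at diazoketone 8. MeLi (2.2 equiv, THF, −78 → 0 °C) should convert 6 into the methyl ketone (3Z)-3-(methoxymethoxy)-7-methylocta-3,6-dien-2-one F7. Its kinetic lithium enolate (LiHMDS, −78 °C) is acylated with CF3CO2CH2CF3 to the diketone (5Z)-1,1,1-trifluoro-5-(methoxymethoxy)-9-methyldeca-5,8-diene-2,4-dione F8, which is not isolated. MsN3, Et3N and water in MeCN then effect detrifluoroacetylative diazo transfer to 8.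

**Further compounds**
F1 | step 6 | (Z)-3-(methoxymethoxy)-7-methylocta-3,6-dienoic acid | OC(=O)C/C(OCOC)=C/CC=C(C)C
F2 | step 6 | (Z)-3-(methoxymethoxy)-7-methylocta-3,6-dienoyl chloride | ClC(=O)C/C(OCOC)=C/CC=C(C)C
F3 | step 14 | lithium bis[4-(methoxymethoxy)phenyl]cuprate | [Li+].COCOc1ccc([Cu-]c2ccc(OCOC)cc2)cc1
F4 | step 14 | [5,7-bis(methoxymethoxy)-2-[4-(methoxymethoxy)phenyl]-8-methyl-6-(3-methylbut-2-enyl)-2H-chromen-4-yl]oxy-trimethylsilane (racemic) | CC(C)=CCc1c(OCOC)c(C)c2c(c1OCOC)C(O[Si](C)(C)C)=CC(c1ccc(OCOC)cc1)O2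
F5 | step 14 | rac-5,7-bis(methoxymethoxy)-2-[4-(methoxymethoxy)phenyl]-8-methyl-6-(3-methylbut-2-enyl)chroman-4-one | CC(C)=CCc1c(OCOC)c(C)c2c(c1OCOC)C(=O)CC(c1ccc(OCOC)cc1)O2
F6 | step 14 | (2R,4R)-5,7-bis(methoxymethoxy)-2-[4-(methoxymethoxy)phenyl]-8-methyl-6-(3-methylbut-2-enyl)chroman-4-ol | CC(C)=CCc1c(OCOC)c(C)c2c(c1OCOC)[C@H](O)C[C@H](c1ccc(OCOC)cc1)O2
F7 | step 4 | (3Z)-3-(methoxymethoxy)-7-methylocta-3,6-dien-2-one | CC(C)=CC/C=C(OCOC)/C(C)=O
F8 | step 4 | (5Z)-1,1,1-trifluoro-5-(methoxymethoxy)-9-methyldeca-5,8-diene-2,4-dione | CC(C)=CC/C=C(OCOC)/C(=O)CC(=O)C(F)(F)F
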